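The slow part of these runs comes after the main conversion: target, once made, sinks again, in eta from 60.3% at 1.25 d to 55.1% at 12.0 d. So the end of a run gives the first rule. The end share f, target at the last reading per unit of substrate converted, is 0.552 in eta, and alpha (0.547) and epsilon (0.548) read the same. Alpha converted 0.0596 M on 0.060 M of reagent, so the two react one to one, and substrate is the limiting reagent in the flask at 1.20 equivalents.

the same everywhere: free catalyst 0.21 mM
- alpha: substrate 0.070 M; reagent 0.060 M; run made earlier
- epsilon: substrate 0.11 M; reagent 0.060 M; run made earlier
- eta: substrate 0.050 M; reagent 0.12 M; run made earlier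
- flask: substrate 0.050 M; reagent 0.0600 M; time 12 d

| run | time / d | target / % | substrate / % |
|---|---|---|---|
| alpha | 0.333 | 20.4 | 75.5 |
| alpha | 1.25 | 52.4 | 21.7 |
| alpha | 4.00 | 47.2 | 14.1 |
| alpha | 12.0 | 46.6 | 14.8 |
| epsilon | 0.333 | 14.4 | 83.9 |
| epsilon | 1.25 | 36.1 | 44.8 |
| epsilon | 4.00 | 30.4 | 45.1 |
| epsilon | 12.0 | 29.8 | 45.6 |
| eta | 0.333 | 28.2 | 67.7 |
| eta | 1.25 | 60.3 | 8.9 |
| eta | 4.00 | 54.0 | 0.9 |
| eta | 12.0 | 55.1 | 0.1 |

(standard deviation of a reading: 0.5 percentage points)

- the earlier runs were read with a standard deviation of 0.5 percentage points

- time, not beyond 12 d, at which the flask holds most target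
- the amount of target, in percent of the substrate charged, at that time

The end share is not the peak, though. Eta's reading at 1.25 d stands a lead L = 10 points above f times its conversion, so a first guess for the flask is f + L = 65.2%. That guess fails, since it needs all substrate converted, and a lead sinks once making stops. The peak falls where the making rate equals the loss, λL. Eta's earliest reading gives λ, counting converted substrate not present as target against the mean lead, as 2.37 d⁻¹. Eta's substrate gives a first-order constant κ of 1.17 d⁻¹ up to 0.333 d and 2.21 d⁻¹ between its first two readings; these are means over each interval, and the second is larger, so neither serves near the peak. Carried on in a straight line from the middles of the two intervals to 1.25 d, κ reaches about 2.98 d⁻¹, and the second round puts the peak at λL/κ = 8.01% of substrate left. That is about 1.29 d, with 60.8% of target. One objection remains: the flask has half of eta's reagent. Alpha, on that same reagent, started at 0.0515 M d⁻¹ against eta's 0.0485 M d⁻¹, which clears the early part, but the late part may run slower and move the time later.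

The forecast says 1.3 d and 60%, close to this reckoning in time and lower in target: “Target peaks when the falling formation rate meets the relaxation loss”.

The flask holds most target at 1.43 d, 59.9% of the substrate charged, with 5.28% of substrate still present at that time.

    reagent + free catalyst → catalyst intermediate A (k = 9750 M⁻¹ h⁻¹)
    substrate + catalyst intermediate A → catalyst intermediate B (k = 856 M⁻¹ h⁻¹)
    catalyst intermediate B → free catalyst + target (k = 13.1 h⁻¹)
    target ⇌ isomer of the product (K = 0.817, k = 0.0464 h⁻¹)
    2 free catalyst ⇌ resting dimer, settled at all times (K = 13400 M⁻¹)

At 12.0 d the flask holds 55.0% of target, as f gives for full conversion (55.2%). The neighbour with 0.036 M of reagent has reagent as its limiting reagent, so f times its conversion gives 39.7%, and that neighbour holds 39.6% of target at 12.0 d.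

Readings and results were generated by integration from invented constants, and the scatter is random.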